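- 4 questions stand on the gamma flask, which is the asked flask followed so far, and one balance of catalyst against stray impurity serves them.

in all of them: left-handed substrate 0.30 M; right-handed substrate 0.30 M; stray impurity 1.9 mM

| flask | coupling partner | protic impurity | free catalyst | remark | time |
|---|---|---|---|---|---|
| gamma | 0.30 M | 0.030 M | 1.5 mM | the very flask that is asked about, followed so far |  |
| alpha | 0.30 M | 0.030 M | 3 mM | run made earlier |  |
| flask | 0.300 M | 0.0300 M | 1.5 mM |  | 8.0 d |

| run | time / h | left-handed product / % |
|---|---|---|
| gamma | 30.0 | 19.0 |
| gamma | 60.0 | 21.8 |
| gamma | 96.0 | 20.5 |
| gamma | 120 | 20.6 |
| gamma | 144 | 18.7 |
| gamma | 192 | 18.0 |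
| alpha | 2.50 | 27.8 |
| alpha | 8.00 | 31.9 |
| alpha | 15.0 | 32.3 |
| alpha | 20.0 | 29.1 |
| alpha | 30.0 | 30.7 |
| alpha | 40.0 | 29.4 |

(scatter of a reading: 1 percentage point)

1. left-handed product, in percent of the left-handed substrate and right-handed substrate together first charged, at 8.0 d
2. the remedy with the largest gain of left-handed product, or "none" below 2 percentage points (south-east / south-west / north / south / none)
3. left-handed product present, with what was taken out counted in, in percent of the left-handed substrate and right-handed substrate together first charged, after south-west
4. left-handed product present, with what was taken out counted in, in percent of the left-handed substrate and right-handed substrate together first charged, after south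

- south-east: at 8.0 d add coupling partner, 100% of the amount charged, then wait 2.5 d
- south-west: at 8.0 d add free catalyst, 100% of the amount charged, then wait 2.5 d
- north: at 8.0 d take out 90% of the left-handed product then present, then wait 2.5 d
- south: change nothing and wait 2.5 d more

- free catalyst is single-handed; left-handed substrate and right-handed substrate are mirror images of each other, charged as a racemate, each of them at the stated concentration
- removed left-handed product is counted in
- what was read earlier has a scatter of 1 percentage point, one standard deviation
- additions bring no volume worth counting

- The alpha flask starts steeply: 27.8% at 2.50 h is an average slope of 0.111 /h as a fraction of the charge.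
- That slope reaches the alpha level, the mean of its readings, 30.2%, in a time scale of 2.72 h, so the knee lies before the reading at 8.00 h.
- The gamma flask is already near its level at 30.0 h; that level, read the same way, is 19.8%, give or take 0.41 percentage points.
- Its first and last readings differ by 1 point, the scatter of one reading, so this reckoning takes the gamma curve as flat.
- A level that moves with the catalyst charge suggests loss of catalyst, and the stray impurity is the candidate, one taken for one.
- In the gamma flask the balance is −0.400 mM: this is the catalyst margin M, free catalyst charged minus stray impurity charged.
- M is negative there, but in the alpha flask it is 1.10 mM.
- South-west brings M in the gamma flask to 1.10 mM, the alpha value, so this reckoning expects the alpha level, a gain of 10 points.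
- South, north and south-east leave M negative, so this reckoning expects 19.8% at 8.0 d and no gain from them.
- The forecast gives 18.6% now, 17.4% after south and 27% after south-west, lower than this reckoning, and says “Fresh catalyst should restart conversion”.
- The flask gives 19.9% at 8.0 d, 19.9% after south and 29.4% after south-west, a gain of 9.5 points; south-east and north gain 0 points and 0 points.

    coupling partner + free catalyst + left-handed substrate → free catalyst + left-handed product (k = 6600 /M²/h)
    coupling partner + free catalyst + right-handed substrate → free catalyst + right-handed product (k = 2800 /M²/h)
    coupling partner + protic impurity → quenched reagent (k = 7.20 /M/h)
    coupling partner ⇌ dormant form (K = 2.20, k = 0.340 /h)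
    free catalyst + stray impurity → spent catalyst (k = 3000 /M/h)

- M gives the stray impurity left in the gamma flask as 21.1% of its charge, and the flask holds 21.1% at 192 h, with free catalyst at 0%.
- In the gamma flask the passing of free catalyst and stray impurity into spent catalyst is part of the reason for the level at 8.0 d: the simulated run without that step gives 30.8%.
- In that run the gain by south-west drops to 0 points, and that change would make the choice of south-west wrong.
- The neighbour flask with 0.51 M of coupling partner has the same M, which gives 21.1% of the stray impurity left; it computes to 21.1% at 192 h, with free catalyst at 0% and left-handed product at 30.0%.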